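**Retrosynthetic overview**

1. The target is 3,5,7-trihydroxyflavone carrying at C8 an R-configured diarylheptanoid carbon. Ring A (C4a, C5, C6, C7, C8, C8a) is a 1,3,5-trioxygenated benzene with oxygens on C5, C7 and C8a. The strategy rests on building this ring so that the C8 chain lies between O7 and O1 while the three oxygens stay different (O1–H free, O7 silylated, O5 ethylated).
2. Ring C is made last: O1–C2 by cyclodehydration and C2–C3 by a Baker–Venkataraman benzoyl shift from the O1 benzoate of a C4a ω-benzyloxyacetyl ketone. The C4a–acyl bond comes from lithiation between O1 (as its methoxymethyl ether) and O5.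
3. Ring A comes from a vinylketene–alkyne benzannulation of 3-ethoxycyclobutenone with a chiral triisopropylsilyl ynol ether, forming C8–C8a and C6–C7.
4. The ynol ether comes from a terminal alkyne by acetylide oxidation and O-silylation. The stereocentre is set by rhodium-catalysed asymmetric conjugate alkynylation of a 1,7-diarylhept-4-en-3-one, itself made by Horner–Wadsworth–Emmons olefination of a dihydroferulic acid-derived aldehyde.
5. Ring order: ring A (step 8), then ring C (step 13); ring B and the two chain arenes are bought in.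

Key step: step 8

Assumption: the (S)-configured ligand in step 4 is taken to give the 5R adduct (alkynyl > CH2C(=O) > CH2CH2Ar > H, the same spatial arrangement as the R centre of the target); the configuration would be assigned on the first batch and the (R)-ligand used if the sense proved opposite.

**Route**

Step 1
Reactants: 1 dihydroferulic acid, 3-(4-hydroxy-3-methoxyphenyl)propanoic acid
Product: 2 benzyl 3-[4-(benzyloxy)-3-methoxyphenyl]propanoate
Conditions: BnBr (2.3 equiv), K2CO3, DMF, 60 °C
Reagents that add atoms: benzyl bromide, BrCc1ccccc1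
Why: Williamson O-alkylation of both the phenoxide and the carboxylate in one pot should protect the phenol as its benzyl ether and give an ester ready for half-reduction.

Step 2
Reactants: 2 benzyl 3-[4-(benzyloxy)-3-methoxyphenyl]propanoate
Product: 3 3-[4-(benzyloxy)-3-methoxyphenyl]propanal
Conditions: i-Bu2AlH (1.1 equiv), CH2Cl2, −78 °C; MeOH, aq. KNaC4H4O6
Reagents that add atoms: none
Why: Partial ester reduction with i-Bu2AlH should stop at the aldehyde because the aluminium hemiacetal is stable at −78 °C and collapses only on work-up.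

Step 3
Reactants: 3 3-[4-(benzyloxy)-3-methoxyphenyl]propanal; 4 dimethyl (2-oxo-4-phenylbutyl)phosphonate
Product: 5 (E)-7-[4-(benzyloxy)-3-methoxyphenyl]-1-phenylhept-4-en-3-one
Conditions: LiCl, i-Pr2NEt, MeCN, rt
Reagents that add atoms: none
Why: Horner–Wadsworth–Emmons olefination under Masamune–Roush conditions with a stabilised β-ketophosphonate should give the E-enone, and the mild amine base avoids self-aldolisation of the enolisable aldehyde.

Step 4
Reactants: 5 (E)-7-[4-(benzyloxy)-3-methoxyphenyl]-1-phenylhept-4-en-3-one; 6 ethynyl(triisopropyl)silane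
Product: 7 (5R)-7-[4-(benzyloxy)-3-methoxyphenyl]-1-phenyl-5-[(triisopropylsilyl)ethynyl]heptan-3-one
Conditions: [Rh(OAc)(C2H4)2]2 (2.5 mol%), (S)-DTBM-SEGPHOS (5.5 mol%), 6 (2 equiv), 1,4-dioxane, 80 °C
Reagents that add atoms: none
Why: Rhodium-catalysed asymmetric conjugate alkynylation, in which an alkynyl complex of monovalent rhodium inserts the enone 1,4 and the oxa-π-allyl is protonated by more alkyne, should set C5 by ligand-controlled choice of the enone face, the bulky silyl group and ligand suppressing alkyne dimerisation.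

Step 5
Reactants: 7 (5R)-7-[4-(benzyloxy)-3-methoxyphenyl]-1-phenyl-5-[(triisopropylsilyl)ethynyl]heptan-3-one
Product: 8 2-{(2R)-4-[4-(benzyloxy)-3-methoxyphenyl]-2-[(triisopropylsilyl)ethynyl]butyl}-2-(2-phenylethyl)-1,3-dioxolane
Conditions: HOCH2CH2OH, TsOH (cat.), toluene, reflux, Dean–Stark
Reagents that add atoms: ethylene glycol, OCCO
Why: Acid-catalysed ketalisation with azeotropic removal of water masks the ketone against the organolithium reagents of steps 7 and 10, and the stereocentre, which bears no acidic hydrogen, is not at risk.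

Step 6
Reactants: 8 2-{(2R)-4-[4-(benzyloxy)-3-methoxyphenyl]-2-[(triisopropylsilyl)ethynyl]butyl}-2-(2-phenylethyl)-1,3-dioxolane
Product: 9 2-{(2R)-4-[4-(benzyloxy)-3-methoxyphenyl]-2-ethynylbutyl}-2-(2-phenylethyl)-1,3-dioxolane
Conditions: Bu4NF, THF, 0 °C → rt
Reagents that add atoms: none
Why: Fluoride-induced protodesilylation of the alkynylsilane should free the terminal alkyne while ketal and benzyl ether are inert.

Step 7
Reactants: 9 2-{(2R)-4-[4-(benzyloxy)-3-methoxyphenyl]-2-ethynylbutyl}-2-(2-phenylethyl)-1,3-dioxolane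
Product: 12 triisopropylsilyl ynol ether {[(3R)-5-[4-(benzyloxy)-3-methoxyphenyl]-3-{[2-(2-phenylethyl)-1,3-dioxolan-2-yl]methyl}pent-1-yn-1-yl]oxy}triisopropylsilane, via lithium acetylide 10 (not isolated), via lithium ynolate 11 (not isolated)
Conditions: n-BuLi (1.0 equiv), THF, −78 °C; t-BuOOLi (from t-BuOOH and LiN(SiMe3)2), −78 → 0 °C; i-Pr3SiOTf, −78 → 0 °C
Reagents that add atoms: tert-butyl hydroperoxide, CC(C)(C)OO; triisopropylsilyl trifluoromethanesulfonate, CC(C)[Si](OS(=O)(=O)C(F)(F)F)(C(C)C)C(C)C
Why: Oxidation of the lithium acetylide by lithium tert-butyl peroxide (attack at the peroxide oxygen, loss of tert-butoxide) should give the ynolate, which the bulky silyl triflate traps at oxygen and not at carbon, and the propargylic C–H is too weakly acidic for the stereocentre to be touched.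

Step 8
Reactants: 12 triisopropylsilyl ynol ether (as in step 7); 13 3-ethoxycyclobut-2-en-1-one
Product: 18 2-{(2R)-4-[4-(benzyloxy)-3-methoxyphenyl]-1-[2-(2-phenylethyl)-1,3-dioxolan-2-yl]butan-2-yl}-5-ethoxy-3-[(triisopropylsilyl)oxy]phenol, via 2-ethoxyvinylketene 14 (not isolated), via vinylcyclobutenone 15 (not isolated), via dienylketene 16 (not isolated), via cyclohexadienone tautomer 17 (not isolated)
Conditions: 13 (1.5 equiv), toluene, 80 → 110 °C
Reagents that add atoms: none
Why: On heating, 13 should open reversibly (4π-electrocyclic) to vinylketene 14, whose ketene C=C adds to ynol ether 12 in a [2+2] cycloaddition that forms the later C8–C8a and C6–C7 bonds and gives cyclobutenone 15; 15 opens (4π) to dienylketene 16, which closes to dienone 17 and tautomerises to phenol 18. This is the Danheiser benzannulation of a cyclobutenone with a trialkylsilyloxyalkyne. Ring A is closed by 6π-electrocyclisation of 16 (re-forming the C4a–C8a bond), and no stereocentre is created because the sp3 ring carbon of 15 is lost on aromatisation. The step needs one selectivity, the orientation of the [2+2] addition, and the polarised siloxyalkyne secures it: its chain-bearing β-carbon is the nucleophilic end and bonds to the ketene carbonyl carbon, so the chain ends up between the free OH (future O1) and the silyloxy group (future O7), with OEt para to it (future O5). Reversible opening of 15 should funnel material through the dienylketene isomer that has the ethoxyvinyl group cis to the ketene carbon, the only one able to cyclise. The existing stereocentre carries a non-acidic hydrogen in a neutral aprotic medium and should pass through unchanged.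

Step 9
Reactants: 18 phenol (as in step 8)
Product: 19 methoxymethyl ether of 18 at the phenolic oxygen (future O1)
Conditions: NaH, THF, 0 °C; MeOCH2Cl, 0 °C → rt
Reagents that add atoms: chloromethyl methyl ether, COCCl
Why: Williamson alkylation of the sodium phenoxide installs a chelating acetal that directs the next metalation; the basic medium leaves ketal, aryl silyl ether and benzyl ether alone.

Step 10
Reactants: 19 methoxymethyl ether (as in step 9); 20 2-(benzyloxy)-N-methoxy-N-methylacetamide
Product: 22 2-(benzyloxy)-1-[aryl]ethan-1-one in which the aryl ring of 19 carries the new acyl group at the carbon between OCH2OMe and OEt (future C4a), via aryllithium 21 (not isolated)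
Conditions: n-BuLi (1.2 equiv), THF, −20 → 0 °C; then 20, −78 → 0 °C; aq. NH4Cl
Reagents that add atoms: none
Why: Directed ortho-metalation should remove the only ring hydrogen flanked by two coordinating alkoxy groups (the other is shielded by the bulky, poorly coordinating silyloxy group), and acylation of the aryllithium by the Weinreb amide stops at the ketone.

Step 11
Reactants: 22 methoxymethyl-protected aryl ketone (as in step 10)
Product: 24 2-(benzyloxy)-1-[2-hydroxyaryl]ethan-1-one (free O1–H, chain at the other ortho position, OEt and OSi(i-Pr)3 retained), via aryl trimethylsilyl ether 23 (not isolated)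
Conditions: Me3SiOTf, 2,2'-bipyridyl, CH2Cl2, 0 °C → rt; then H2O
Reagents that add atoms: none
Why: Silyl triflate/bipyridyl cleavage of an aromatic methoxymethyl ether passes through a pyridinium salt and the aryl silyl ether in a non-acidic medium, and the ketone-derived dioxolane is too hindered to enter the same pathway, so ketal, benzyl ethers and the bulky aryl silyl ether should survive.

Step 12
Reactants: 24 hydroxy ketone (as in step 11)
Product: 25 benzoate ester of 24 at O1
Conditions: BzCl, Et3N, DMAP (cat.), CH2Cl2, 0 °C → rt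
Reagents that add atoms: benzoyl chloride, O=C(Cl)c1ccccc1
Why: DMAP-catalysed O-acylation of the hindered, hydrogen-bonded phenol places the benzoyl group where the Baker–Venkataraman shift needs it.

Step 13
Reactants: 25 benzoate (as in step 12)
Product: 27 3-(benzyloxy)-8-{(3R)-1-[4-(benzyloxy)-3-methoxyphenyl]-5-oxo-7-phenylheptan-3-yl}-5-ethoxy-2-phenyl-7-[(triisopropylsilyl)oxy]-4H-chromen-4-one, via 1,3-diketone 26 (not isolated)
Conditions: LiN(SiMe3)2 (3 equiv), THF, −78 → 0 °C; AcOH quench; then conc. HCl/AcOH (1:20), 70 °C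
Reagents that add atoms: none
Why: In the Baker–Venkataraman rearrangement the α-benzyloxy ketone enolate attacks the neighbouring benzoate through a six-membered transition state to give the 1,3-diketone, and acid then closes ring C by 6-exo-trig attack of O1–H on the benzoyl carbonyl with loss of water, the aqueous acid hydrolysing the dioxolane at the same time.

Step 14
Reactants: 27 protected flavone (as in step 13)
Product: 28 3,5-dihydroxy-8-[(3R)-1-(4-hydroxy-3-methoxyphenyl)-5-oxo-7-phenylheptan-3-yl]-2-phenyl-7-[(triisopropylsilyl)oxy]-4H-chromen-4-one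
Conditions: BCl3 (8 equiv), C6HMe5 (6 equiv), CH2Cl2, −78 → 0 °C; MeOH, then H2O
Reagents that add atoms: none
Why: Lewis-acid ether cleavage should remove both benzyl groups (benzyl cation captured by pentamethylbenzene, which prevents C-benzylation of ring A) and the 5-O-ethyl group (boron chelated between O5 and the C4 carbonyl, chloride attack on ethyl), while the non-chelated guaiacol methyl ether persists and O7 stays blocked.

Step 15
Reactants: 28 7-O-silyl flavonol (as in step 14)
Product: 29 target, 3,5,7-trihydroxy-8-[(3R)-1-(4-hydroxy-3-methoxyphenyl)-5-oxo-7-phenylheptan-3-yl]-2-phenyl-4H-chromen-4-one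
Conditions: Bu4NF, AcOH, THF, 0 °C
Reagents that add atoms: none
Why: Fluoride desilylation of the aryl silyl ether, buffered with acetic acid to protect the base- and air-sensitive polyphenol, should release the 7-hydroxyl and give the target.

**Compound list**

1 | dihydroferulic acid | COc1cc(CCC(=O)O)ccc1O | starting material
2 | benzyl 3-[4-(benzyloxy)-3-methoxyphenyl]propanoate | COc1cc(CCC(=O)OCc2ccccc2)ccc1OCc1ccccc1 | intermediate
3 | 3-[4-(benzyloxy)-3-methoxyphenyl]propanal | COc1cc(CCC=O)ccc1OCc1ccccc1 | intermediate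
4 | dimethyl (2-oxo-4-phenylbutyl)phosphonate | COP(=O)(CC(=O)CCc1ccccc1)OC | starting material
5 | (E)-7-[4-(benzyloxy)-3-methoxyphenyl]-1-phenylhept-4-en-3-one | COc1cc(CC/C=C/C(=O)CCc2ccccc2)ccc1OCc1ccccc1 | intermediate
6 | ethynyl(triisopropyl)silane | C#C[Si](C(C)C)(C(C)C)C(C)C | starting material
7 | (5R)-alkynyl ketone | COc1cc(CC[C@H](CC(=O)CCc2ccccc2)C#C[Si](C(C)C)(C(C)C)C(C)C)ccc1OCc1ccccc1 | intermediate
8 | dioxolane of 7 | COc1cc(CC[C@H](CC2(CCc3ccccc3)OCCO2)C#C[Si](C(C)C)(C(C)C)C(C)C)ccc1OCc1ccccc1 | intermediate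
9 | terminal alkyne | COc1cc(CC[C@H](CC2(CCc3ccccc3)OCCO2)C#C)ccc1OCc1ccccc1 | intermediate
10 | lithium acetylide of 9 | COc1cc(CC[C@H](CC2(CCc3ccccc3)OCCO2)C#C[Li])ccc1OCc1ccccc1 | intermediate
11 | lithium ynolate | COc1cc(CC[C@H](CC2(CCc3ccccc3)OCCO2)C#CO[Li])ccc1OCc1ccccc1 | intermediate
12 | triisopropylsilyl ynol ether (key-step precursor) | COc1cc(CC[C@H](CC2(CCc3ccccc3)OCCO2)C#CO[Si](C(C)C)(C(C)C)C(C)C)ccc1OCc1ccccc1 | intermediate
13 | 3-ethoxycyclobut-2-en-1-one | CCOC1=CC(=O)C1 | starting material
14 | 3-ethoxybuta-1,3-dien-1-one (2-ethoxyvinylketene) | CCOC(=C)C=C=O | intermediate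
15 | 4-(1-ethoxyethenyl)-3-silyloxy-2-alkylcyclobut-2-en-1-one, either configuration at the ring sp3 carbon | COc1cc(CC[C@H](CC2(CCc3ccccc3)OCCO2)C2=C(O[Si](C(C)C)(C(C)C)C(C)C)C(C(=C)OCC)C2=O)ccc1OCc1ccccc1 | intermediate
16 | dienylketene, ethoxyvinyl cis to the ketene carbon | COc1cc(CC[C@H](CC2(CCc3ccccc3)OCCO2)C(=C=O)/C(O[Si](C(C)C)(C(C)C)C(C)C)=C\C(=C)OCC)ccc1OCc1ccccc1 | intermediate
17 | cyclohexa-2,4-dienone tautomer of 18 | COc1cc(CC[C@H](CC2(CCc3ccccc3)OCCO2)C2=C(O[Si](C(C)C)(C(C)C)C(C)C)C=C(OCC)CC2=O)ccc1OCc1ccccc1 | intermediate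
18 | 2-alkyl-5-ethoxy-3-(triisopropylsilyloxy)phenol (key-step product) | COc1cc(CC[C@H](CC2(CCc3ccccc3)OCCO2)c2c(O)cc(OCC)cc2O[Si](C(C)C)(C(C)C)C(C)C)ccc1OCc1ccccc1 | intermediate
19 | methoxymethyl ether of 18 | COc1cc(CC[C@H](CC2(CCc3ccccc3)OCCO2)c2c(OCOC)cc(OCC)cc2O[Si](C(C)C)(C(C)C)C(C)C)ccc1OCc1ccccc1 | intermediate
20 | 2-(benzyloxy)-N-methoxy-N-methylacetamide | CON(C)C(=O)COCc1ccccc1 | starting material
21 | aryllithium, Li between OCH2OMe and OEt | COc1cc(CC[C@H](CC2(CCc3ccccc3)OCCO2)c2c(OCOC)c([Li])c(OCC)cc2O[Si](C(C)C)(C(C)C)C(C)C)ccc1OCc1ccccc1 | intermediate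
22 | methoxymethyl-protected ω-benzyloxy ketone | COc1cc(CC[C@H](CC2(CCc3ccccc3)OCCO2)c2c(OCOC)c(C(=O)COCc3ccccc3)c(OCC)cc2O[Si](C(C)C)(C(C)C)C(C)C)ccc1OCc1ccccc1 | intermediate
23 | aryl trimethylsilyl ether | COc1cc(CC[C@H](CC2(CCc3ccccc3)OCCO2)c2c(O[Si](C)(C)C)c(C(=O)COCc3ccccc3)c(OCC)cc2O[Si](C(C)C)(C(C)C)C(C)C)ccc1OCc1ccccc1 | intermediate
24 | 2-hydroxyaryl ω-benzyloxy ketone | COc1cc(CC[C@H](CC2(CCc3ccccc3)OCCO2)c2c(O)c(C(=O)COCc3ccccc3)c(OCC)cc2O[Si](C(C)C)(C(C)C)C(C)C)ccc1OCc1ccccc1 | intermediate
25 | O1 benzoate of 24 | COc1cc(CC[C@H](CC2(CCc3ccccc3)OCCO2)c2c(OC(=O)c3ccccc3)c(C(=O)COCc3ccccc3)c(OCC)cc2O[Si](C(C)C)(C(C)C)C(C)C)ccc1OCc1ccccc1 | intermediate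
26 | 2-(benzyloxy)-1-(2-hydroxyaryl)-3-phenylpropane-1,3-dione, labile centre at C2 undefined | COc1cc(CC[C@H](CC2(CCc3ccccc3)OCCO2)c2c(O)c(C(=O)C(OCc3ccccc3)C(=O)c3ccccc3)c(OCC)cc2O[Si](C(C)C)(C(C)C)C(C)C)ccc1OCc1ccccc1 | intermediate
27 | 3-O-benzyl-5-O-ethyl-7-O-silyl flavone with free chain ketone | COc1cc(CC[C@H](CC(=O)CCc2ccccc2)c2c(O[Si](C(C)C)(C(C)C)C(C)C)cc(OCC)c3c(=O)c(OCc4ccccc4)c(-c4ccccc4)oc23)ccc1OCc1ccccc1 | intermediate
28 | 7-O-triisopropylsilyl flavonol | COc1cc(CC[C@H](CC(=O)CCc2ccccc2)c2c(O[Si](C(C)C)(C(C)C)C(C)C)cc(O)c3c(=O)c(O)c(-c4ccccc4)oc23)ccc1O | intermediate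
29 | CNP0164153.1 | COc1cc(CC[C@H](CC(=O)CCc2ccccc2)c2c(O)cc(O)c3c(=O)c(O)c(-c4ccccc4)oc23)ccc1O | target

**Step count and risks**

Total steps: 15. Longest linear sequence: 15 (from dihydroferulic acid 1; compounds 4, 6, 13 and 20 are purchased).

Steps most likely to fail:

1. Step 8 (benzannulation). The donor-substituted cyclobutenone may open only at temperatures where the ynol silyl ether undergoes a 1,3-silyl shift to a silylketene. The vinylketene may also be consumed by O-acylation of phenol already formed before it meets the branched alkyne. The fallback sets out from ynol ether 12 and comes back at phenol 18. It no longer makes the ketene by electrocyclic opening but by base-induced elimination, and it separates cycloaddition from aromatisation. Commercial ethyl (E)-3-ethoxybut-2-enoate is saponified (LiOH, THF/H2O) to (E)-3-ethoxybut-2-enoic acid F1 and converted with (COCl)2 and catalytic DMF into (E)-3-ethoxybut-2-enoyl chloride F2. Slow addition of F2 to 12 and Et3N in CH2Cl2 at 0 °C → rt should generate the same vinylketene 14 by 1,4-dehydrochlorination and trap it as cyclobutenone 15. This is the known cycloaddition of silyloxyalkynes with vinylketenes made from unsaturated acid chlorides. Cyclobutenone 15 is isolated and then heated briefly in toluene to give 18 through 16 and 17.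

2. Step 7 (ynolate formation and O-silylation). Oxygen transfer from the peroxide to the branched acetylide may be incomplete, and the ynolate may be silylated at carbon or protonated on work-up. The fallback sets out from enone 5 and comes back at ynol ether 12 through ynolate 11, using ester homologation instead of alkyne oxidation. Conjugate addition of nitromethane to 5 under iminium catalysis by a 9-amino-9-deoxy-epi-cinchona primary amine with benzoic acid (pseudo-enantiomer chosen for the 5R adduct) should give (5R)-7-[4-(benzyloxy)-3-methoxyphenyl]-5-(nitromethyl)-1-phenylheptan-3-one F3. Ketalisation (HOCH2CH2OH, TsOH) gives the nitro dioxolane F4. Nef-type oxidation of the primary nitro group (NaNO2, AcOH, DMSO, 35 °C) gives the (2R)-carboxylic acid F5, and Me3SiCHN2/MeOH gives its methyl ester F6. Kowalski homologation (LiCHBr2 from CH2Br2 and lithium 2,2,6,6-tetramethylpiperidide, THF, −78 °C; then LiN(SiMe3)2 and n-BuLi, warming) passes through the dibromomethyl ketone F7 (as its enolate) and, by 1,2-shift of the chiral carbon with retention, to ynolate 11, which i-Pr3SiCl silylates to 12.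

3. Step 10 (directed metalation and acylation). Deprotonation at the benzylic CH2 of the aryl benzyl ether with Wittig rearrangement may compete, and the hindered aryllithium may enolise the α-alkoxy amide and return protonated arene. The fallback sets out from phenol 18 and comes back at hydroxy ketone 24, bypassing 19–23 and using no organolithium on the substrate. Magnesium-mediated ortho-formylation (MgCl2, Et3N, paraformaldehyde, MeCN, reflux; Casnati–Skattebøl) should put the formyl group at the only free position ortho to the hydroxyl and give salicylaldehyde F8. Addition of excess BnOCH2MgCl (THF, −78 → 0 °C) gives the benzylic carbinol F9 as both epimers, and MnO2 (CH2Cl2, rt) oxidises the benzylic alcohol to 24.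

**Further compounds**

F1 | step 8 | (E)-3-ethoxybut-2-enoic acid | CCO/C(C)=C/C(=O)O
F2 | step 8 | (E)-3-ethoxybut-2-enoyl chloride | CCO/C(C)=C/C(=O)Cl
F3 | step 7 | (5R)-7-[4-(benzyloxy)-3-methoxyphenyl]-5-(nitromethyl)-1-phenylheptan-3-one | COc1cc(CC[C@H](CC(=O)CCc2ccccc2)C[N+](=O)[O-])ccc1OCc1ccccc1
F4 | step 7 | 2-{(2R)-4-[4-(benzyloxy)-3-methoxyphenyl]-2-(nitromethyl)butyl}-2-(2-phenylethyl)-1,3-dioxolane | COc1cc(CC[C@H](CC2(CCc3ccccc3)OCCO2)C[N+](=O)[O-])ccc1OCc1ccccc1
F5 | step 7 | (2R)-4-[4-(benzyloxy)-3-methoxyphenyl]-2-{[2-(2-phenylethyl)-1,3-dioxolan-2-yl]methyl}butanoic acid | COc1cc(CC[C@H](CC2(CCc3ccccc3)OCCO2)C(=O)O)ccc1OCc1ccccc1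
F6 | step 7 | methyl ester of F5 | COc1cc(CC[C@H](CC2(CCc3ccccc3)OCCO2)C(=O)OC)ccc1OCc1ccccc1
F7 | step 7 | dibromomethyl ketone from F6 | COc1cc(CC[C@H](CC2(CCc3ccccc3)OCCO2)C(=O)C(Br)Br)ccc1OCc1ccccc1
F8 | step 10 | salicylaldehyde from 18 (CHO between OH and OEt) | COc1cc(CC[C@H](CC2(CCc3ccccc3)OCCO2)c2c(O)c(C=O)c(OCC)cc2O[Si](C(C)C)(C(C)C)C(C)C)ccc1OCc1ccccc1
F9 | step 10 | 2-(benzyloxy)-1-(2-hydroxyaryl)ethanol, both carbinol epimers | COc1cc(CC[C@H](CC2(CCc3ccccc3)OCCO2)c2c(O)c(C(O)COCc3ccccc3)c(OCC)cc2O[Si](C(C)C)(C(C)C)C(C)C)ccc1OCc1ccccc1
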